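**Retrosynthetic overview**
- Target (both benzylic centres S) ⇒ bis(isopropenyl) diaryl ether phenol: one twofold, catalyst-controlled hydro-prenylation adds both C5 tails and sets both stereocentres.
- Bis(isopropenyl) compound ⇒ bis(acetyl) diaryl ether by twofold Wittig methylenation.
- Bis(acetyl) diaryl ether ⇒ key disconnection at the diaryl ether C–O bond: SNAr of 1-(2-fluoro-4-methylphenyl)ethanone by the 5-OH of 1-(2,5-dihydroxy-4-methylphenyl)ethanone (2-OH masked by chelation to its own acetyl group).
- 1-(2,5-Dihydroxy-4-methylphenyl)ethanone ⇒ methylhydroquinone + acetic acid.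
- No ring is formed; both benzene rings are bought. Order of events: acylation → C–O bond → olefination → side chains and stereocentres.

Assumption: tert-butyl (2-methylbut-3-en-2-yl) carbonate is bought as a catalog reagent (otherwise one uncounted operation from 2-methylbut-3-en-2-ol and Boc2O); in the twofold steps the half-converted and catalyst-bound species are not numbered.

**Step 1**
Reactants: 1 2-methylbenzene-1,4-diol (methylhydroquinone)
Product: 3 1-(2,5-dihydroxy-4-methylphenyl)ethanone, via difluoroboron chelate 2 (not isolated)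
Conditions: AcOH, BF3·OEt2 (3 equiv), 100 °C; then H2O, 80 °C
Reagents that add atoms: acetic acid CC(=O)O
Why: BF3-mediated Friedel–Crafts (Nencki/Fries-type) C-acylation goes to the position ortho to one OH and para to the methyl group, the most activated and least hindered site, and the product is held as its O,O-BF2 chelate 2, which stops a second acylation and is hydrolysed on work-up.

**Step 2**
Reactants: 3 1-(2,5-dihydroxy-4-methylphenyl)ethanone; 4 1-(2-fluoro-4-methylphenyl)ethanone (1.0 equiv)
Product: 5 1-[5-(2-acetyl-5-methylphenoxy)-2-hydroxy-4-methylphenyl]ethanone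
Conditions: K2CO3 (1.2 equiv), degassed DMSO, 100 °C, Ar
Reagents that add atoms: none
Why: Nucleophilic aromatic substitution (SNAr, addition–elimination) forms the diaryl ether C–O bond, because the fluoride of 4 is activated by its ortho acetyl group and only the 5-OH of 3 reacts, the 2-OH being tied up in the hydrogen bond/potassium chelate with its ortho carbonyl and its phenoxide delocalised into that carbonyl.

**Step 3**
Reactants: 5 1-[5-(2-acetyl-5-methylphenoxy)-2-hydroxy-4-methylphenyl]ethanone
Product: 6 5-methyl-4-[5-methyl-2-(prop-1-en-2-yl)phenoxy]-2-(prop-1-en-2-yl)phenol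
Conditions: Ph3PCH3Br (5 equiv), KOtBu (5 equiv), THF, 0 → 60 °C; neutral work-up, fast chromatography on base-washed silica
Reagents that add atoms: methyltriphenylphosphonium bromide C[P+](c1ccccc1)(c1ccccc1)c1ccccc1.[Br-]
Why: Twofold Wittig methylenation in which excess ylide first deprotonates the phenol and then converts both aryl methyl ketones into isopropenyl groups; no stereocentre is involved.

**Step 4**
Reactants: 6 5-methyl-4-[5-methyl-2-(prop-1-en-2-yl)phenoxy]-2-(prop-1-en-2-yl)phenol
Product: 9 5-methyl-2-[(2S)-6-methylhept-5-en-2-yl]-4-{5-methyl-2-[(2S)-6-methylhept-5-en-2-yl]phenoxy}phenol (CNP0354307.1), via O-silylated diene 7 (not isolated), via O-silylated target 8 (not isolated)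
Conditions: Cu(OAc)2 (10 mol%), (S)-DTBM-SEGPHOS (11 mol%), (MeO)2MeSiH (5 equiv), THF, 40 °C; tert-butyl (2-methylbut-3-en-2-yl) carbonate (3 equiv) by syringe pump over 10 h, Ar sweep; then K2CO3 (cat.), MeOH, rt
Reagents that add atoms: tert-butyl (2-methylbut-3-en-2-yl) carbonate C=CC(C)(C)OC(=O)OC(C)(C)C
Why: Proposed new method: twofold CuH-catalysed enantioselective anti-Markovnikov hydro-prenylation of α-methylstyrenes, in which L*CuH (after the silane has silylated the phenol in the flask) adds across each ArC(CH3)=CH2 with copper on the terminal carbon and hydride on the Re face of the benzylic carbon (enantiodetermining, sets both S centres), the primary alkylcopper then attacks the unhindered CH2= end of the tertiary allylic carbonate in an SN2′ sense (its α-carbon is quaternary, so only the linear prenyl isomer can form), and the expelled tert-butyl carbonate loses CO2 to give L*Cu–OtBu, which the silane returns to L*CuH; slow addition keeps the alkylcopper, not CuH, as the species that meets the carbonate; the closest known reaction types are the CuH/DTBM-SEGPHOS anti-Markovnikov hydroamination of 1,1-disubstituted alkenes and the CuH hydroallylation of vinylarenes with allyl phosphates, neither shown with a tertiary-carbonate prenyl donor on α-methylstyrenes or twofold.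

**Compound list**
1 | 2-methylbenzene-1,4-diol (methylhydroquinone) | Cc1cc(O)ccc1O | starting material
2 | O,O′-difluoroboron chelate of 3 (BF2 bridging the 2-O and the carbonyl O; 2,2-difluoro-6-hydroxy-4,7-dimethyl-1,3,2-benzodioxaborinine) | CC1=[O+][B-](F)(F)Oc2cc(C)c(O)cc21 | intermediate
3 | 1-(2,5-dihydroxy-4-methylphenyl)ethanone | CC(=O)c1cc(O)c(C)cc1O | intermediate
4 | 1-(2-fluoro-4-methylphenyl)ethanone | CC(=O)c1ccc(C)cc1F | starting material
5 | 1-[5-(2-acetyl-5-methylphenoxy)-2-hydroxy-4-methylphenyl]ethanone | CC(=O)c1cc(Oc2cc(C)ccc2C(C)=O)c(C)cc1O | intermediate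
6 | 5-methyl-4-[5-methyl-2-(prop-1-en-2-yl)phenoxy]-2-(prop-1-en-2-yl)phenol | CC(=C)c1cc(Oc2cc(C)ccc2C(C)=C)c(C)cc1O | intermediate
7 | dimethoxy(methyl)silyl ether of 6 | CC(=C)c1cc(Oc2cc(C)ccc2C(C)=C)c(C)cc1O[Si](C)(OC)OC | intermediate
8 | dimethoxy(methyl)silyl ether of 9 (both side-chain centres S) | CC(C)=CCC[C@H](C)c1cc(Oc2cc(C)ccc2[C@@H](C)CCC=C(C)C)c(C)cc1O[Si](C)(OC)OC | intermediate
9 | 5-methyl-2-[(2S)-6-methylhept-5-en-2-yl]-4-{5-methyl-2-[(2S)-6-methylhept-5-en-2-yl]phenoxy}phenol | CC(C)=CCC[C@H](C)c1cc(Oc2cc(C)ccc2[C@@H](C)CCC=C(C)C)c(C)cc1O | target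

**Step count**
Total: 4 steps. Longest linear sequence: 4 steps (1 → 3 → 5 → 6 → 9).

**Steps most likely to fail**

Step 4 (the proposed new reaction). Risks:
- CuH may consume the carbonate (SN2′ reduction, hydrosilylation of released CO2) faster than it adds to the hindered, ortho-substituted 1,1-disubstituted alkenes.
- The sense and level of induction are untested. (S)-DTBM-SEGPHOS is a working assignment to be checked on 5-methyl-2-(prop-1-en-2-yl)phenol; the (R)-ligand is used if the model gives the opposite sense.
- At 95% ee per site the product would be about 95:5 dr (>99.8% ee), and the minor diastereomer would have to be removed by preparative chiral SFC.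

Fallback with known chemistry, setting out from 6 and coming back at 9: 6 is silylated (TBSCl, imidazole, DMF) to the TBS ether of 6 F1. Enantioselective hydroboration of both 1,1-disubstituted aryl alkenes (chiral NHC–Cu, B2pin2, MeOH, or chiral iminopyridine-oxazoline cobalt with HBpin, catalyst enantiomer chosen for S) gives the bis(pinacol boronate) F2. Matteson homologation (BrCH2Cl, n-BuLi, THF, −78 °C → rt) gives the chain-extended bis(pinacol boronate) F3. B-alkyl Suzuki–Miyaura coupling with 1-bromo-2-methylprop-1-ene (Pd(OAc)2/RuPhos, K3PO4, toluene/H2O, 80 °C) gives the TBS ether of the target F4, and TBAF in THF returns 9.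

Step 2 (SNAr). Risks: arylation of the chelated 2-OH or double arylation, air oxidation of the hydroquinone phenoxide, and sluggish substitution because the para methyl group weakens the activation. Fallback, setting out from 3 and coming back at 5: copper-catalysed Ullmann etherification of 3 with purchased 1-(2-bromo-4-methylphenyl)ethanone (CC(=O)c1ccc(C)cc1Br; CuI 10 mol%, picolinic acid 20 mol%, K3PO4, DMSO, 90 °C). Here the ortho-carbonyl group accelerates oxidative addition instead of stabilising a Meisenheimer adduct, and the lower temperature favours the free 5-OH. It makes no new compound (none F0).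

Step 3 (twofold Wittig). Risks: enolisation of the ketones by the ylide, incomplete conversion of the phenoxide-deactivated ketone, and acid-induced dimerisation of the o-isopropenylphenol on purification. Fallback, setting out from 5 and coming back at 6: addition of MeMgBr (6 equiv, THF, 0 °C → rt) to both ketones gives the bis(tertiary carbinol) F5. Dehydration (cat. TsOH, toluene, 80 °C, high dilution, water removal) returns 6.

**Further compounds**
F1 | step 4 | tert-butyl(dimethyl)silyl ether of 6 | CC(=C)c1cc(Oc2cc(C)ccc2C(C)=C)c(C)cc1O[Si](C)(C)C(C)(C)C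
F2 | step 4 | TBS ether of 5-methyl-2-[(2S)-1-(4,4,5,5-tetramethyl-1,3,2-dioxaborolan-2-yl)propan-2-yl]-4-{5-methyl-2-[(2S)-1-(4,4,5,5-tetramethyl-1,3,2-dioxaborolan-2-yl)propan-2-yl]phenoxy}phenol | CC1(C)OB(C[C@H](C)c2cc(Oc3cc(C)ccc3[C@@H](C)CB4OC(C)(C)C(C)(C)O4)c(C)cc2O[Si](C)(C)C(C)(C)C)OC1(C)C
F3 | step 4 | TBS ether of 5-methyl-2-[(2S)-4-(4,4,5,5-tetramethyl-1,3,2-dioxaborolan-2-yl)butan-2-yl]-4-{5-methyl-2-[(2S)-4-(4,4,5,5-tetramethyl-1,3,2-dioxaborolan-2-yl)butan-2-yl]phenoxy}phenol | CC1(C)OB(CC[C@H](C)c2cc(Oc3cc(C)ccc3[C@@H](C)CCB4OC(C)(C)C(C)(C)O4)c(C)cc2O[Si](C)(C)C(C)(C)C)OC1(C)C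
F4 | step 4 | tert-butyl(dimethyl)silyl ether of 9 | CC(C)=CCC[C@H](C)c1cc(Oc2cc(C)ccc2[C@@H](C)CCC=C(C)C)c(C)cc1O[Si](C)(C)C(C)(C)C
F0 | step 2 | none | none
F5 | step 3 | 2-(2-hydroxypropan-2-yl)-4-[2-(2-hydroxypropan-2-yl)-5-methylphenoxy]-5-methylphenol | CC(C)(O)c1cc(Oc2cc(C)ccc2C(C)(C)O)c(C)cc1O
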